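The data were computed for substances that don't exist.

Count each flask's ring by its lost time τ, the mean hour at which its substrate entered whatever slowly becomes ring.

| flask | substrate | activator | remark | time |
|---|---|---|---|---|
| south-east | 0.068 M | 0.102 M | run made earlier |  |
| north-east | 0.068 M | 0.051 M | run made earlier |  |
| east | 0.068 M | 0.20 M | run made earlier |  |
| larch | 0.068 M | 0.102 M (fed, over 2.5 h) | all else is in the flask from the start; the feed brings no volume worth counting | 4.0 h |
| alder | 0.068 M | 0.102 M | everything together at the start | 4.0 h |
| oak | 0.068 M (fed, over 2.5 h) | 0.102 M | all else is in the flask from the start; the feed brings no volume worth counting | 4.0 h |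
| maple | 0.068 M | 0.102 M (in portions, 3, over 2.5 h) | first portion at the start, last at 2.5 h | 4.0 h |

| run | time / h | ring / % | substrate / % |
|---|---|---|---|
| south-east | 0.667 | 13 | 14 |
| south-east | 1.33 | 22 | 1 |
| south-east | 2.00 | 33 | 2 |
| south-east | 2.50 | 44 | 0 |
| north-east | 1.00 | 9 | 37 |
| north-east | 2.00 | 21 | 27 |
| north-east | 3.00 | 35 | 28 |
| north-east | 4.00 | 43 | 24 |
| east | 1.00 | 18 | 0 |
| east | 2.00 | 38 | 0 |
| east | 3.00 | 53 | 1 |
| east | 4.00 | 64 | 3 |

(readings scatter by 1.5 percentage points)

- which flask leads in amount of ring, in percent of the substrate charged ("all alike" within 1.5 percentage points) (larch / alder / oak / maple / all alike)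
- how much ring is there at the end, in percent of the substrate charged: larch
- how much ring is there at the end, in percent of the substrate charged: alder
- how much ring is there at the end, in percent of the substrate charged: oak
- how much ring is there at the end, in percent of the substrate charged: maple

- a reading or a percentage of ring counts all its forms, free or not

In the east run, substrate read 0 % at 1.00 h while ring read 18 %, so something unseen stood between them, and I took its turning into ring as a first-order step. The last east reading, with that run's own τ set aside, gave the ring constant k, the negative logarithm of the share not yet ring divided by the time: 0.255 /h. Ring at time t, as a share of the substrate that gets through, is then one minus exp(−k(t−τ)). Alder repeats the south-east recipe, whose reading at 2.50 h gave τ = 0.230 h, so I reckoned 61.8 % for alder. Larch, oak and maple have their doses centred on 1.25 h, which gave 50.5 % for each.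

The forecast named alder with 61 %, then maple 49 %, larch 48 % and oak 46 %, each dosed flask below my figure, saying “Delay only costs ring.”

The flasks gave 60.3 % in alder, 48.5 % in maple, 47.5 % in larch and 44.7 % in oak, so alder led.

    activator + ring ⇌ idle adduct, settled at all times (K = 4.10 /M)
    substrate + activator → activated form (k = 0.940 /M/min)
    substrate + activated form → open dimer (k = 0.00290 /M/min)
    activated form → ring (k = 0.00420 /min)

With k, these results put τ at 0.381 h for alder, 1.40 h for maple, 1.48 h for larch and 1.68 h for oak, the dosed values later than my 1.25 h. In alder at 2.00 h, substrate stood at 0.829 % and activated form at 64.1 %, which was turning into ring with a half-life of 2.8 h. In oak, the step making activated form reached the midpoint of its turnover up to 4.0 h at 1.48 h.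

Oak with 0.025 M of activator, less than the substrate charge, makes activator the limiting reagent, allowing a share 36.8 % of the substrate if the two combine one to one; the feed supplies that share by 0.919 h, so I put τ at 0.460 h, and k then gives an estimate of 21.9 % ring. That flask gave 18.0 % ring, with 62.9 % of the substrate charged and 0.148 % of its own activator charge left.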